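**Plan**
The target is 3,6-dibromo-2-(3,5-dibromo-2-hydroxyphenoxy)phenol: ring A is the 2,4-dibromo-6-aryloxyphenol ring, ring B carries C1' OH, C2' ether O and bromines at C3' and C6'.
Retrosynthesis first removes the O–CH3 protecting bond on ring A and traces the C1'–OH bond back to a C1'–B bond, then cuts the C2'–O ether bond and the C1'–B bond in one operation.
The enabling feature is that C1' and C2' are adjacent heteroatom-bearing carbons flanked by the C6' and C3' bromines. They are the two symmetry-equivalent termini of 3,6-dibromobenzyne, so insertion of that aryne into the O–B bond of a ring A aryl borate sets both bonds with no regiochemical choice.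
Forward, the ring B aryne precursor (two steps from 2,5-dibromophenol) and the ring A borate (three steps from 3,5-dibromosalicylaldehyde) are joined in step 6; C–B oxidation and O-demethylation finish the route. No ring is formed at any stage.
The target has no stereocentre, so no stereochemistry has to be set.

Key step: step 6

Remark: 2,5-dibromophenol, 3,5-dibromosalicylaldehyde and pinacolborane are taken as commercial; the diaryl ether axis is not configurationally stable, so no stereocontrol is planned.

**Route**

Step 1
Reactants: 1 2,5-dibromophenol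
Product: 2 (2,5-dibromophenoxy)trimethylsilane
Conditions: (Me3Si)2NH (0.6 equiv), THF, 65 °C; volatiles removed in vacuo
Reagents that add atoms: hexamethyldisilazane, C[Si](C)(C)N[Si](C)(C)C
Why: Silylation of the phenol oxygen by hexamethyldisilazane (silyl ether formation) gives only ammonia as by-product, so the crude ether can go straight into the lithiation.

Step 2
Reactants: 2 (2,5-dibromophenoxy)trimethylsilane
Product: 5 3,6-dibromo-2-(trimethylsilyl)phenyl trifluoromethanesulfonate, via [3,6-dibromo-2-(trimethylsilyloxy)phenyl]lithium 3 (not isolated), via lithium 3,6-dibromo-2-(trimethylsilyl)phenoxide 4 (not isolated)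
Conditions: LiN(iPr)2 (1.1 equiv), THF, −78 °C; then Tf2O (1.3 equiv), −78 to 0 °C
Reagents that add atoms: trifluoromethanesulfonic anhydride, O=S(=O)(OS(=O)(=O)C(F)(F)F)C(F)(F)F
Why: The amide base removes the one proton flanked by the silyloxy group and a bromine (directed ortho-metalation), aryllithium 3 should undergo the 1,3 O-to-C silyl shift (retro-Brook rearrangement) to phenoxide 4 faster than it loses lithium bromide at −78 °C, and 4 is triflated on oxygen, which is the usual one-pot entry to ortho-silylaryl triflates.

Step 3
Reactants: 6 3,5-dibromo-2-hydroxybenzaldehyde (3,5-dibromosalicylaldehyde)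
Product: 7 3,5-dibromo-2-methoxybenzaldehyde
Conditions: MeI, K2CO3, DMF, 25 °C
Reagents that add atoms: iodomethane, CI
Why: Williamson O-methylation of the acidic phenol proceeds with MeI and K2CO3 in DMF, and the aldehyde and the aryl bromides do not react.

Step 4
Reactants: 7 3,5-dibromo-2-methoxybenzaldehyde
Product: 9 3,5-dibromo-2-methoxyphenol, via 3,5-dibromo-2-methoxyphenyl formate 8 (not isolated)
Conditions: mCPBA, CH2Cl2, 40 °C; then MeOH, Et3N (cat.), 25 °C
Reagents that add atoms: 3-chloroperoxybenzoic acid, OOC(=O)c1cccc(Cl)c1
Why: In this Baeyer–Villiger (Dakin-type) oxidation of an ortho-methoxybenzaldehyde the aryl group bearing the ortho oxygen donor migrates in the tetrahedral peracid adduct to give formate 8, which base-catalysed methanolysis converts into the phenol.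

Step 5
Reactants: 9 3,5-dibromo-2-methoxyphenol; 10 pinacolborane (4,4,5,5-tetramethyl-1,3,2-dioxaborolane)
Product: 11 2-(3,5-dibromo-2-methoxyphenoxy)-4,4,5,5-tetramethyl-1,3,2-dioxaborolane
Conditions: 10 (1.1 equiv), Et3N (5 mol%), toluene, 60 °C; volatiles removed in vacuo, used crude under argon
Reagents that add atoms: none
Why: Protonolysis of the B–H bond by the acidic phenol (dehydrogenative O-borylation, the reaction by which aryloxy pinacol borates are made in situ for phenol C–H borylation) is irreversible through loss of hydrogen and leaves no protic by-product that could later quench an aryl anion.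

Step 6
Reactants: 5 3,6-dibromo-2-(trimethylsilyl)phenyl trifluoromethanesulfonate; 11 2-(3,5-dibromo-2-methoxyphenoxy)-4,4,5,5-tetramethyl-1,3,2-dioxaborolane
Product: 14 2-[3,6-dibromo-2-(3,5-dibromo-2-methoxyphenoxy)phenyl]-4,4,5,5-tetramethyl-1,3,2-dioxaborolane, via 3,6-dibromobenzyne 12 (not isolated), via C1' aryl anion potassium salt 13 (not isolated)
Conditions: 11 (3 equiv), KF (1.5 equiv), 18-crown-6 (1.5 equiv), THF, −20 to 0 °C; aq NH4Cl work-up
Reagents that add atoms: none
Why: Proposed new method: fluoride strips the trimethylsilyl group from 5 and triflate departs to give aryne 12, while part of 11 becomes a fluoroborate ate complex whose aryloxy oxygen (or the aryloxide it releases) adds to one aryne carbon, forming the C2'–O bond and aryl anion 13. Anion 13 is then borylated at C1' either by a 1,3 O-to-C boron shift through a four-membered transition state or, more probably, by a second trigonal molecule of 11, which gives 14 and returns aryloxide to carry a chain, so the net result is insertion of the aryne into the O–B bond. The closest known reactions are aryne insertions into N–Si and S–Sn sigma bonds, the fluoride-mediated O-arylation of phenols by ortho-silylaryl triflates, aryne nucleophile/electrophile three-component couplings and the borylation of aryl anions by alkoxy pinacol borates. No ring is closed and no stereocentre is created. Regioselectivity is not needed because the two aryne carbons of 12 are symmetry-equivalent; what is needed is borylation of 13 ahead of protonation or loss of the neighbouring bromide, and this is secured by the boron delivered with the attacking oxygen, by keeping trigonal 11 in excess over fluoride, by the aprotic medium and by the low temperature. The two bromines make 12 strongly electrophilic and stabilise 13 inductively.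

Step 7
Reactants: 14 2-[3,6-dibromo-2-(3,5-dibromo-2-methoxyphenoxy)phenyl]-4,4,5,5-tetramethyl-1,3,2-dioxaborolane
Product: 15 3,6-dibromo-2-(3,5-dibromo-2-methoxyphenoxy)phenol
Conditions: H2O2 (30% aq), then NaOH (aq), THF, 0 °C
Reagents that add atoms: hydrogen peroxide, OO
Why: Hydroperoxide adds to boron and the aryl group migrates from boron to oxygen at C1' (boronate oxidation) before the borate ester hydrolyses to the phenol; adding peroxide before base at 0 °C should let oxidation outpace protodeboronation, and the aryl bromides and ethers are inert.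

Step 8
Reactants: 15 3,6-dibromo-2-(3,5-dibromo-2-methoxyphenoxy)phenol
Product: 16 3,6-dibromo-2-(3,5-dibromo-2-hydroxyphenoxy)phenol
Conditions: BBr3, CH2Cl2, −78 to 25 °C; then H2O
Reagents that add atoms: none
Why: BBr3 coordinates the methoxy oxygen and bromide removes the methyl group (Lewis acid cleavage of an aryl methyl ether), while the diaryl ether, which has no sp3 carbon on oxygen, and the four C–Br bonds are untouched; aqueous work-up frees both phenols.

**Compound list**
1 | 2,5-dibromophenol | Oc1cc(Br)ccc1Br | starting material
2 | (2,5-dibromophenoxy)trimethylsilane | C[Si](C)(C)Oc1cc(Br)ccc1Br | intermediate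
3 | [3,6-dibromo-2-(trimethylsilyloxy)phenyl]lithium | [Li]c1c(Br)ccc(Br)c1O[Si](C)(C)C | intermediate
4 | lithium 3,6-dibromo-2-(trimethylsilyl)phenoxide | [Li+].[O-]c1c(Br)ccc(Br)c1[Si](C)(C)C | intermediate
5 | 3,6-dibromo-2-(trimethylsilyl)phenyl trifluoromethanesulfonate | C[Si](C)(C)c1c(Br)ccc(Br)c1OS(=O)(=O)C(F)(F)F | intermediate
6 | 3,5-dibromo-2-hydroxybenzaldehyde (3,5-dibromosalicylaldehyde) | O=Cc1cc(Br)cc(Br)c1O | starting material
7 | 3,5-dibromo-2-methoxybenzaldehyde | COc1c(Br)cc(Br)cc1C=O | intermediate
8 | 3,5-dibromo-2-methoxyphenyl formate | COc1c(Br)cc(Br)cc1OC=O | intermediate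
9 | 3,5-dibromo-2-methoxyphenol | COc1c(Br)cc(Br)cc1O | intermediate
10 | pinacolborane (4,4,5,5-tetramethyl-1,3,2-dioxaborolane) | CC1(C)OBOC1(C)C | starting material
11 | 2-(3,5-dibromo-2-methoxyphenoxy)-4,4,5,5-tetramethyl-1,3,2-dioxaborolane | COc1c(Br)cc(Br)cc1OB1OC(C)(C)C(C)(C)O1 | intermediate
12 | 3,6-dibromobenzyne (1,4-dibromo-2,3-didehydrobenzene) | BrC1=CC=C(Br)C#C1 | intermediate
13 | potassium 3,6-dibromo-2-(3,5-dibromo-2-methoxyphenoxy)benzen-1-ide (aryl anion at C1') | COc1c(Br)cc(Br)cc1Oc1[c-]c(Br)ccc1Br.[K+] | intermediate
14 | 2-[3,6-dibromo-2-(3,5-dibromo-2-methoxyphenoxy)phenyl]-4,4,5,5-tetramethyl-1,3,2-dioxaborolane | COc1c(Br)cc(Br)cc1Oc1c(Br)ccc(Br)c1B1OC(C)(C)C(C)(C)O1 | intermediate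
15 | 3,6-dibromo-2-(3,5-dibromo-2-methoxyphenoxy)phenol | COc1c(Br)cc(Br)cc1Oc1c(Br)ccc(Br)c1O | intermediate
16 | 3,6-dibromo-2-(3,5-dibromo-2-hydroxyphenoxy)phenol | Oc1c(Br)cc(Br)cc1Oc1c(Br)ccc(Br)c1O | target

**Step count and risks**
Total: 8 steps. Longest linear sequence: 6 steps (from 6 through steps 3, 4, 5, 6, 7 and 8).

Step 6 (proposed method). Capture of aryl anion 13 by boron may lose to protonation or to ejection of the neighbouring bromide, and fluoride may be held by the borate so that the aryne is released too slowly. The fallback uses known chemistry, sets out from phenol 9 and returns at 15, bypassing 10 to 14. Nucleophilic aromatic substitution of the fluoride of commercial 3,6-dibromo-2-fluorobenzaldehyde (O=Cc1c(F)c(Br)ccc1Br) by 9 (K2CO3, DMF, 80 °C) should give 3,6-dibromo-2-(3,5-dibromo-2-methoxyphenoxy)benzaldehyde F1. Baeyer–Villiger oxidation (mCPBA, CH2Cl2) would lead to 3,6-dibromo-2-(3,5-dibromo-2-methoxyphenoxy)phenyl formate F2, and methanolysis (MeOH, Et3N cat.) would deliver 15, after which step 8 follows.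

Step 2. Aryllithium 3 may lose lithium bromide or undergo halogen migration before the silyl shift, or the amide may attack silicon at oxygen instead of deprotonating the ring. The fallback sets out from 1 and returns at 5, replacing the intramolecular silyl shift by an external in situ quench. Protection of 1 with chloromethyl methyl ether and iPr2NEt (CH2Cl2) gives 1,4-dibromo-2-(methoxymethoxy)benzene F3. Metalation with LiN(iPr)2 in the presence of Me3SiCl (THF, −78 °C) is meant to silylate the transient [3,6-dibromo-2-(methoxymethoxy)phenyl]lithium F4 as it forms, giving [3,6-dibromo-2-(methoxymethoxy)phenyl]trimethylsilane F5. Acetal cleavage (HCl cat., MeOH, 25 °C) would give 3,6-dibromo-2-(trimethylsilyl)phenol F6, and triflation (Tf2O, pyridine, CH2Cl2, 0 °C) gives 5.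

Step 5. Incomplete O-borylation, or hydrolysis of the B–O bond on handling, would leave free phenol that acts as a proton source for the aryl anion in step 6. The fallback sets out from 9 and returns at 11. It is an ester exchange at boron with 2-isopropoxy-4,4,5,5-tetramethyl-1,3,2-dioxaborolane (CC(C)OB1OC(C)(C)C(C)(C)O1) in toluene, with propan-2-ol distilled out to drive the equilibrium. No compound outside the list is made (F0).

Further compounds
F1 | step 6 | 3,6-dibromo-2-(3,5-dibromo-2-methoxyphenoxy)benzaldehyde | COc1c(Br)cc(Br)cc1Oc1c(Br)ccc(Br)c1C=O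
F2 | step 6 | 3,6-dibromo-2-(3,5-dibromo-2-methoxyphenoxy)phenyl formate | COc1c(Br)cc(Br)cc1Oc1c(Br)ccc(Br)c1OC=O
F3 | step 2 | 1,4-dibromo-2-(methoxymethoxy)benzene | COCOc1cc(Br)ccc1Br
F4 | step 2 | [3,6-dibromo-2-(methoxymethoxy)phenyl]lithium | [Li]c1c(Br)ccc(Br)c1OCOC
F5 | step 2 | [3,6-dibromo-2-(methoxymethoxy)phenyl]trimethylsilane | COCOc1c(Br)ccc(Br)c1[Si](C)(C)C
F6 | step 2 | 3,6-dibromo-2-(trimethylsilyl)phenol | Oc1c(Br)ccc(Br)c1[Si](C)(C)C
F0 | step 5 | none | none
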